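**Assumption:** the target has no stereocentre and its only alkene carries two identical methyl groups, so it is achiral and no stereocontrol is needed.

## Retrosynthetic overview

- The tetramethoxybenzene core comes from reduction and O-methylation of a 2,5-dimethoxy-3,6-bis(indol-3-yl)-1,4-benzoquinone, itself made from the 2,5-dichloroquinone by hydrolysis and O-methylation.
- Key C–C disconnections: both aryl–indole bonds. Each is made by an acid-promoted Michael (conjugate) addition of an indole C3 to 2,5-dichloro-1,4-benzoquinone or its mono-indolyl derivative, followed by re-oxidation of the hydroquinone.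
- 5-Prenylindole comes from 5-bromoindole by N-silylation, Br/Li exchange, alkylation with prenyl bromide and desilylation.
- Ring order: no ring is built. Both indoles and the six-membered quinone ring are bought preformed; the central ring only becomes a benzene ring in the last step.

## Route

**Step 1**
Reactants: 1 5-bromo-1H-indole
Product: 3 5-bromo-1-(triisopropylsilyl)-1H-indole, via sodium indolide 2 (not isolated)
Conditions: NaH (1.2 equiv), THF, 0 °C; then TIPSCl (1.1 equiv), 0 °C → rt
Reagents that add atoms: chlorotriisopropylsilane (TIPSCl), CC(C)[Si](Cl)(C(C)C)C(C)C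
Why: NaH deprotonates the indole N–H and the indolide is N-silylated (N-protection); the bulky silyl group blocks N–H and C2 metalation in the next step.

**Step 2**
Reactants: 3 5-bromo-1-(triisopropylsilyl)-1H-indole; 4 prenyl bromide (1-bromo-3-methylbut-2-ene)
Product: 6 5-(3-methylbut-2-en-1-yl)-1-(triisopropylsilyl)-1H-indole, via aryllithium 5 (not isolated)
Conditions: t-BuLi (2.1 equiv), THF, −78 °C; then 4 (1.5 equiv), −78 °C → rt
Reagents that add atoms: none
Why: Bromine–lithium exchange is fast at −78 °C, and the aryllithium undergoes SN2 allylic alkylation at the unhindered primary carbon of prenyl bromide.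

**Step 3**
Reactants: 6 5-(3-methylbut-2-en-1-yl)-1-(triisopropylsilyl)-1H-indole
Product: 7 5-(3-methylbut-2-en-1-yl)-1H-indole (5-prenylindole)
Conditions: TBAF (1.1 equiv), THF, 0 °C → rt; aqueous work-up
Reagents that add atoms: none
Why: Fluoride-mediated N-desilylation is driven by the strong Si–F bond and leaves the prenyl alkene untouched.

**Step 4**
Reactants: 8 1H-indole; 9 2,5-dichloro-1,4-benzoquinone
Product: 11 2,5-dichloro-3-(1H-indol-3-yl)cyclohexa-2,5-diene-1,4-dione, via hydroquinone adduct 10 (not isolated)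
Conditions: conc. HCl (cat.), THF, rt; then DDQ (1.0 equiv), rt
Reagents that add atoms: none
Why: Acid-promoted Michael (conjugate, Friedel–Crafts-type) addition of indole C3 to the unsubstituted β-carbon of the activated chloroquinone gives the aryl hydroquinone, which DDQ dehydrogenates back to the quinone; no stereocentre is formed.

**Step 5**
Reactants: 11 2,5-dichloro-3-(1H-indol-3-yl)cyclohexa-2,5-diene-1,4-dione; 7 5-(3-methylbut-2-en-1-yl)-1H-indole
Product: 13 2,5-dichloro-3-(1H-indol-3-yl)-6-[5-(3-methylbut-2-en-1-yl)-1H-indol-3-yl]cyclohexa-2,5-diene-1,4-dione, via bis(indolyl)hydroquinone 12 (not isolated)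
Conditions: Zn(OTf)2 (1.0 equiv), THF, rt; then Ag2CO3 on Celite (2 equiv), rt
Reagents that add atoms: none
Why: A second Michael addition, of 5-prenylindole C3 to the only remaining C–H position of quinone 11, runs under mild Lewis-acid activation that spares the prenyl alkene, and Ag2CO3 then oxidises the hydroquinone to the quinone.

**Step 6**
Reactants: 13 2,5-dichloro-3-(1H-indol-3-yl)-6-[5-(3-methylbut-2-en-1-yl)-1H-indol-3-yl]cyclohexa-2,5-diene-1,4-dione
Product: 14 2,5-dihydroxy-3-(1H-indol-3-yl)-6-[5-(3-methylbut-2-en-1-yl)-1H-indol-3-yl]cyclohexa-2,5-diene-1,4-dione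
Conditions: 10% aq. NaOH, MeOH, reflux; then 1 M HCl to pH 2
Reagents that add atoms: sodium hydroxide, [Na+].[OH-]
Why: The two vinylogous acyl chlorides undergo addition–elimination with hydroxide, and the product is drawn out of the equilibrium as its stabilised dianion, reprotonated on acidification.

**Step 7**
Reactants: 14 2,5-dihydroxy-3-(1H-indol-3-yl)-6-[5-(3-methylbut-2-en-1-yl)-1H-indol-3-yl]cyclohexa-2,5-diene-1,4-dione
Product: 15 3-(1H-indol-3-yl)-2,5-dimethoxy-6-[5-(3-methylbut-2-en-1-yl)-1H-indol-3-yl]cyclohexa-2,5-diene-1,4-dione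
Conditions: Me2SO4 (2.5 equiv), K2CO3 (3 equiv), acetone, reflux
Reagents that add atoms: dimethyl sulfate, COS(=O)(=O)OC
Why: The acidic vinylogous-acid hydroxyls are O-alkylated (Williamson-type) under K2CO3, a base too weak to deprotonate and methylate the indole N–H.

**Step 8**
Reactants: 15 3-(1H-indol-3-yl)-2,5-dimethoxy-6-[5-(3-methylbut-2-en-1-yl)-1H-indol-3-yl]cyclohexa-2,5-diene-1,4-dione
Product: 17 3-[4-(1H-indol-3-yl)-2,3,5,6-tetramethoxyphenyl]-5-(3-methylbut-2-en-1-yl)-1H-indole (target), via dimethoxyhydroquinone 16 (not isolated)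
Conditions: Na2S2O4 (excess), THF/H2O, rt, Ar; extract with degassed EtOAc and concentrate; then Me2SO4 (4 equiv), K2CO3 (6 equiv), degassed acetone, reflux, Ar
Reagents that add atoms: dimethyl sulfate, COS(=O)(=O)OC
Why: Dithionite reduction of the quinone aromatises the central ring, and Williamson O-methylation of the two phenols then gives the tetramethoxybenzene without touching the indole N–H or the prenyl group; no stereocentre is present.

## Compound list

1 | 5-bromo-1H-indole | Brc1ccc2[nH]ccc2c1 | starting material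
2 | sodium 5-bromoindol-1-ide | [Na+].Brc1ccc2[n-]ccc2c1 | intermediate
3 | 5-bromo-1-(triisopropylsilyl)-1H-indole | CC(C)[Si](C(C)C)(C(C)C)n1ccc2cc(Br)ccc21 | intermediate
4 | prenyl bromide (1-bromo-3-methylbut-2-ene) | CC(C)=CCBr | starting material
5 | 5-lithio-1-(triisopropylsilyl)-1H-indole | [Li]c1ccc2c(c1)ccn2[Si](C(C)C)(C(C)C)C(C)C | intermediate
6 | 5-(3-methylbut-2-en-1-yl)-1-(triisopropylsilyl)-1H-indole | CC(C)=CCc1ccc2c(c1)ccn2[Si](C(C)C)(C(C)C)C(C)C | intermediate
7 | 5-(3-methylbut-2-en-1-yl)-1H-indole | CC(C)=CCc1ccc2[nH]ccc2c1 | intermediate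
8 | 1H-indole | c1ccc2[nH]ccc2c1 | starting material
9 | 2,5-dichloro-1,4-benzoquinone | O=C1C=C(Cl)C(=O)C=C1Cl | starting material
10 | 2,5-dichloro-3-(1H-indol-3-yl)benzene-1,4-diol | Oc1cc(Cl)c(O)c(-c2c[nH]c3ccccc23)c1Cl | intermediate
11 | 2,5-dichloro-3-(1H-indol-3-yl)cyclohexa-2,5-diene-1,4-dione | O=C1C=C(Cl)C(=O)C(-c2c[nH]c3ccccc23)=C1Cl | intermediate
12 | 2,5-dichloro-3-(1H-indol-3-yl)-6-[5-(3-methylbut-2-en-1-yl)-1H-indol-3-yl]benzene-1,4-diol | Oc1c(Cl)c(-c2c[nH]c3ccccc23)c(O)c(Cl)c1-c1c[nH]c2ccc(CC=C(C)C)cc12 | intermediate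
13 | 2,5-dichloro-3-(1H-indol-3-yl)-6-[5-(3-methylbut-2-en-1-yl)-1H-indol-3-yl]cyclohexa-2,5-diene-1,4-dione | O=C1C(Cl)=C(-c2c[nH]c3ccccc23)C(=O)C(Cl)=C1-c1c[nH]c2ccc(CC=C(C)C)cc12 | intermediate
14 | 2,5-dihydroxy-3-(1H-indol-3-yl)-6-[5-(3-methylbut-2-en-1-yl)-1H-indol-3-yl]cyclohexa-2,5-diene-1,4-dione | O=C1C(O)=C(-c2c[nH]c3ccccc23)C(=O)C(O)=C1-c1c[nH]c2ccc(CC=C(C)C)cc12 | intermediate
15 | 3-(1H-indol-3-yl)-2,5-dimethoxy-6-[5-(3-methylbut-2-en-1-yl)-1H-indol-3-yl]cyclohexa-2,5-diene-1,4-dione | COC1=C(-c2c[nH]c3ccccc23)C(=O)C(OC)=C(-c2c[nH]c3ccc(CC=C(C)C)cc23)C1=O | intermediate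
16 | 2-(1H-indol-3-yl)-3,6-dimethoxy-5-[5-(3-methylbut-2-en-1-yl)-1H-indol-3-yl]benzene-1,4-diol | COc1c(-c2c[nH]c3ccccc23)c(O)c(OC)c(-c2c[nH]c3ccc(CC=C(C)C)cc23)c1O | intermediate
17 | 3-[4-(1H-indol-3-yl)-2,3,5,6-tetramethoxyphenyl]-5-(3-methylbut-2-en-1-yl)-1H-indole | COc1c(OC)c(-c2c[nH]c3ccc(CC=C(C)C)cc23)c(OC)c(OC)c1-c1c[nH]c2ccccc12 | target

## Summary

Total step count: 8.
Longest linear sequence: 7 steps (steps 1, 2, 3, 5, 6, 7, 8, from 5-bromoindole); the indole/quinone branch (step 4) joins at step 5.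

**Steps most likely to fail**

Step 2 (prenylation of the aryllithium). The risks are Wurtz-type side reactions, SN2′ attack giving the 1,1-dimethylallyl isomer, and incomplete exchange. The fallback sets out from 3 and comes back at 6. Stille coupling of 3 with allyltributylstannane (Pd(PPh3)4, toluene, 110 °C) gives 5-allyl-1-(triisopropylsilyl)-1H-indole F1, with no regiochemical ambiguity. Olefin cross-metathesis of F1 with excess 2-methyl-2-butene (second-generation Grubbs catalyst, CH2Cl2, 40 °C) converts the allyl group into the prenyl group of 6.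

Step 5 (second conjugate addition). Quinone 11 is less electrophilic and more hindered than 9, and 7 is the precious, acid-sensitive partner. The fallback sets out from 7 and 9 and comes back at 12, by reversing the order in which the two indoles are attached. Indole 7 is first added to the much more electrophilic 9 (Zn(OTf)2, THF, rt) to give 2,5-dichloro-3-[5-(3-methylbut-2-en-1-yl)-1H-indol-3-yl]benzene-1,4-diol F2. This is oxidised without isolation (Ag2CO3 on Celite) to 2,5-dichloro-3-[5-(3-methylbut-2-en-1-yl)-1H-indol-3-yl]cyclohexa-2,5-diene-1,4-dione F3. Cheap, robust indole 8 is then used in excess for the slower addition to F3 (Zn(OTf)2, THF, rt), which gives hydroquinone 12; this is oxidised to 13 as in step 5.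

Step 8 (reductive methylation). The risks are re-oxidation of the hydroquinone, sluggish methylation of the two hindered phenols, and competing N-methylation if forced. The fallback sets out from 15 and comes back at 17. Treatment of 15 with Boc2O and catalytic DMAP in MeCN gives the N,N′-bis(tert-butoxycarbonyl) derivative of quinone 15 F4. Reduction with Na2S2O4 (THF/H2O, Ar) gives the N,N′-bis(tert-butoxycarbonyl) derivative of hydroquinone 16 F5, which is not isolated. With both nitrogens blocked it can be methylated under forcing conditions (NaH, MeI, DMF, 0 °C → rt) to the N,N′-bis(tert-butoxycarbonyl) derivative of the target F6. K2CO3 in MeOH at reflux then removes both Boc groups to give 17.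

## Further compounds

F1 | step 2 | 5-allyl-1-(triisopropylsilyl)-1H-indole | C=CCc1ccc2c(c1)ccn2[Si](C(C)C)(C(C)C)C(C)C
F2 | step 5 | 2,5-dichloro-3-[5-(3-methylbut-2-en-1-yl)-1H-indol-3-yl]benzene-1,4-diol | Oc1cc(Cl)c(O)c(-c2c[nH]c3ccc(CC=C(C)C)cc23)c1Cl
F3 | step 5 | 2,5-dichloro-3-[5-(3-methylbut-2-en-1-yl)-1H-indol-3-yl]cyclohexa-2,5-diene-1,4-dione | O=C1C=C(Cl)C(=O)C(-c2c[nH]c3ccc(CC=C(C)C)cc23)=C1Cl
F4 | step 8 | N,N′-bis(tert-butoxycarbonyl) derivative of quinone 15 (one Boc group on each indole nitrogen) | COC1=C(-c2cn(C(=O)OC(C)(C)C)c3ccccc23)C(=O)C(OC)=C(-c2cn(C(=O)OC(C)(C)C)c3ccc(CC=C(C)C)cc23)C1=O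
F5 | step 8 | N,N′-bis(tert-butoxycarbonyl) derivative of hydroquinone 16 (one Boc group on each indole nitrogen) | COc1c(-c2cn(C(=O)OC(C)(C)C)c3ccccc23)c(O)c(OC)c(-c2cn(C(=O)OC(C)(C)C)c3ccc(CC=C(C)C)cc23)c1O
F6 | step 8 | N,N′-bis(tert-butoxycarbonyl) derivative of target 17 (one Boc group on each indole nitrogen) | COc1c(OC)c(-c2cn(C(=O)OC(C)(C)C)c3ccc(CC=C(C)C)cc23)c(OC)c(OC)c1-c1cn(C(=O)OC(C)(C)C)c2ccccc12
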